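**Plan**
- Retrosynthesis: cut the acetate and tiglate C–O bonds, then three C–C bonds of the benzene ring, C2–C3, C4–C5 and C5–C6 (C1 carries the carbinol chain, C2 OMe, C4 CH3, C5 OH).
- Enabling feature: the benzene ring is a 1,2,4,5-tetrasubstituted hydroquinone. Its C2 oxygen (beside the side chain) is methylated and its para C5 oxygen (beside the C4 methyl) is free. An alkenyl(methoxy)carbene chromium complex, a terminal alkyne and one CO assemble exactly this 4-methoxyphenol array.
- Forward: Sonogashira coupling joins a C3 and a C2 piece to an enynol. Epoxidation, opening and ketalisation give a dioxolane (auxiliary ring) with two different CH2O arms. The alkyne is then taken through methyl ketone, enol triflate and stannane to the carbene complex.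
- The arene, the only ring of the target, is closed from this complex, propyne and a CO ligand. Silylation, PMB removal, tigloylation, ketal hydrolysis, acetylation and desilylation finish the synthesis.
- Stereochemistry: the one stereocentre is set by a Katsuki–Sharpless epoxidation with D-(−)-tartrate, and no bond to it is broken later. R results because the opened epoxide CH2 becomes the tiglate arm and the original CH2OH the acetate arm.

Key step: step 9

Remark: in the SMILES strings, chromium carbonyl species are drawn with formal Cr=C=O bonds, and the η6-arene complex is written as arene and Cr(CO)3 fragment joined by a dot. The carbinol carbon of the target is R (OH > CH2O-tigloyl > CH2OAc > aryl) and the enoate is E (tiglate).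

Step 1
Reactants: 1 2-bromoprop-2-en-1-ol; 2 ethynyltrimethylsilane
Product: 3 2-methylidene-4-(trimethylsilyl)but-3-yn-1-ol
Conditions: PdCl2(PPh3)2 (2 mol %), CuI (4 mol %), Et3N (3 equiv), THF, rt
Reagents that add atoms: none
Why: Sonogashira coupling of a 2-bromo-1-alkene with a terminal alkyne is routine, leaves the free allylic hydroxyl alone, and the silyl cap blocks reaction at the far alkyne end and keeps the small enynol and its epoxide non-volatile.

Step 2
Reactants: 3 2-methylidene-4-(trimethylsilyl)but-3-yn-1-ol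
Product: 4 {(2R)-2-[(trimethylsilyl)ethynyl]oxiran-2-yl}methanol
Conditions: Ti(OiPr)4 (10 mol %), D-(−)-diisopropyl tartrate (12 mol %), t-BuOOH (2 equiv, decane), 4 Å MS, CH2Cl2, −20 °C
Reagents that add atoms: tert-butyl hydroperoxide, CC(C)(C)OO
Why: Katsuki–Sharpless asymmetric epoxidation: the allylic hydroxyl ties the alkene to the titanium tartrate so that the alkyne is ignored and one alkene face is attacked, D-(−)-tartrate making the new quaternary centre R in the same sense as it converts 2-methylprop-2-en-1-ol into (R)-2-methylglycidol; 2-alkynyl allylic alcohols are known substrates and the catalytic, sieve-dried protocol limits opening of the 2,2-disubstituted oxirane.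

Step 3
Reactants: 4 {(2R)-2-[(trimethylsilyl)ethynyl]oxiran-2-yl}methanol
Product: 6 (2R)-2-ethynyl-3-[(4-methoxybenzyl)oxy]propane-1,2-diol, via desilylated epoxy alcohol 5 (not isolated)
Conditions: 4-MeOC6H4CH2OH (3 equiv), NaH (2.5 equiv), DMF, 0 → 60 °C; H2O
Reagents that add atoms: 4-methoxybenzyl alcohol, COc1ccc(CO)cc1
Why: The alkoxide first cleaves the alkynyl C–Si bond and then opens the 2,2-disubstituted epoxide by SN2 attack at its CH2 terminus, so no bond to the stereocentre is touched; a competing Payne rearrangement is harmless because it is degenerate here and passes through a C2-symmetric transition state that returns the same enantiomer.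

Step 4
Reactants: 6 (2R)-2-ethynyl-3-[(4-methoxybenzyl)oxy]propane-1,2-diol
Product: 7 (4S)-4-ethynyl-4-{[(4-methoxybenzyl)oxy]methyl}-2,2-dimethyl-1,3-dioxolane
Conditions: Me2C(OMe)2 (3 equiv), PPTS (5 mol %), CH2Cl2, rt
Reagents that add atoms: 2,2-dimethoxypropane, COC(C)(C)OC
Why: Acid-catalysed transketalisation closes the five-membered dioxolane over the tertiary and the primary hydroxyl, which masks both protic groups in one operation and leaves the two CH2O arms permanently distinguishable (ketal versus PMB ether).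

Step 5
Reactants: 7 (4S)-4-ethynyl-4-{[(4-methoxybenzyl)oxy]methyl}-2,2-dimethyl-1,3-dioxolane
Product: 8 1-[(4S)-4-{[(4-methoxybenzyl)oxy]methyl}-2,2-dimethyl-1,3-dioxolan-4-yl]ethan-1-one
Conditions: Ph3PAuNTf2 (2 mol %), H2O (5 equiv), 1,4-dioxane, 60 °C
Reagents that add atoms: water, O
Why: Gold-catalysed Markovnikov hydration of a terminal alkyne gives the methyl ketone without added Brønsted acid, so ketal and PMB ether should survive, and the product cannot epimerise or undergo β-elimination because the carbon next to the carbonyl on that side carries no hydrogen.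

Step 6
Reactants: 8 1-[(4S)-4-{[(4-methoxybenzyl)oxy]methyl}-2,2-dimethyl-1,3-dioxolan-4-yl]ethan-1-one
Product: 10 1-[(4S)-4-{[(4-methoxybenzyl)oxy]methyl}-2,2-dimethyl-1,3-dioxolan-4-yl]ethenyl trifluoromethanesulfonate, via potassium enolate 9 (not isolated)
Conditions: KN(SiMe3)2 (1.2 equiv), THF, −78 °C; PhNTf2 (1.3 equiv), −78 → 0 °C
Reagents that add atoms: N-phenylbis(trifluoromethanesulfonimide), O=S(=O)(N(c1ccccc1)S(=O)(=O)C(F)(F)F)C(F)(F)F
Why: Kinetic deprotonation can occur only at the methyl group and O-sulfonylation of the enolate gives the 1,1-disubstituted enol triflate, so the site of the later carbon–metal bond is fixed by constitution instead of depending on the regiochemistry of a hydrometalation next to a quaternary carbon.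

Step 7
Reactants: 10 1-[(4S)-4-{[(4-methoxybenzyl)oxy]methyl}-2,2-dimethyl-1,3-dioxolan-4-yl]ethenyl trifluoromethanesulfonate
Product: 11 trimethyl{1-[(4S)-4-{[(4-methoxybenzyl)oxy]methyl}-2,2-dimethyl-1,3-dioxolan-4-yl]ethenyl}stannane
Conditions: Me3SnSnMe3 (1.2 equiv), Pd(PPh3)4 (5 mol %), LiCl (6 equiv), THF, 65 °C
Reagents that add atoms: hexamethyldistannane, C[Sn](C)(C)[Sn](C)(C)C
Why: Palladium-catalysed stannylation of an enol triflate with a hexaalkyldistannane and LiCl (Stille-type coupling) is the established bridge from ketones to regiodefined alkenylstannanes and touches neither ketal nor PMB ether.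

Step 8
Reactants: 11 trimethyl{1-[(4S)-4-{[(4-methoxybenzyl)oxy]methyl}-2,2-dimethyl-1,3-dioxolan-4-yl]ethenyl}stannane; 12 hexacarbonylchromium
Product: 15 pentacarbonyl{methoxy[1-((4S)-4-{[(4-methoxybenzyl)oxy]methyl}-2,2-dimethyl-1,3-dioxolan-4-yl)ethenyl]methylidene}chromium, via alkenyllithium 13 (not isolated), via lithium acylchromate 14 (not isolated)
Conditions: MeLi (1.05 equiv), THF, −78 °C; Cr(CO)6 (1.2 equiv), THF, −78 → 0 °C; MeOTf (1.5 equiv), CH2Cl2, 0 °C
Reagents that add atoms: methyl trifluoromethanesulfonate, COS(=O)(=O)C(F)(F)F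
Why: Fischer carbene synthesis: tin–lithium exchange at −78 °C gives the alkenyllithium cold enough to hold back β-elimination of the dioxolane oxygen, the carbanion adds to a CO ligand of Cr(CO)6, and O-methylation of the acylchromate gives the methoxycarbene, a sequence well known for alkenylstannanes made from enol triflates.

Step 9
Reactants: 15 pentacarbonyl{methoxy[1-((4S)-4-{[(4-methoxybenzyl)oxy]methyl}-2,2-dimethyl-1,3-dioxolan-4-yl)ethenyl]methylidene}chromium; 16 propyne
Product: 18 4-methoxy-5-[(4S)-4-{[(4-methoxybenzyl)oxy]methyl}-2,2-dimethyl-1,3-dioxolan-4-yl]-2-methylphenol, via tricarbonylchromium arene complex 17 (not isolated)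
Conditions: propyne (5 equiv), THF (0.1 M), sealed vessel, Ar, 55 °C; then air, Et2O, rt
Reagents that add atoms: none
Why: Thermal loss of one CO ligand from 15 frees a coordination site for propyne, which inserts into the Cr=C bond with its CH end bonding to the carbene carbon, and a CO ligand then migrates onto the methyl-bearing carbon to give a chromium-bound dienylketene. The six-membered ring closes by a six-electron electrocyclisation that links the ketene carbonyl carbon to the terminal =CH2 carbon of the alkenyl group; enolisation of the cyclohexadienone gives the phenol as its Cr(CO)3 complex 17, and air removes the metal. The closest known reaction type is this very one, the Dötz benzannulation of alkenyl(alkoxy)carbene chromium complexes with terminal alkynes, for which 2-substituted propenyl complexes are reliable partners. The bonds C2–C3, C4–C5 and C5–C6 are formed, the carbene carbon ends as C2–OMe beside the side chain and the CO carbon as C5–OH beside the methyl group, so the two hydroquinone oxygens never have to be told apart afterwards. No stereocentre is created; the existing one carries no hydrogen, lies outside the reacting π system and keeps all four bonds, and the planar chirality of 17 disappears on demetalation. The selectivity required is the orientation of alkyne insertion, secured by the size difference between CH3 and H on propyne, which steers the substituted alkyne carbon away from the crowded carbene carbon and next to the incoming CO, while phenol formation over CO-free products is favoured by the alkenyl (not aryl) complex, the donor solvent and the excess of alkyne.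

Step 10
Reactants: 18 4-methoxy-5-[(4S)-4-{[(4-methoxybenzyl)oxy]methyl}-2,2-dimethyl-1,3-dioxolan-4-yl]-2-methylphenol
Product: 19 tert-butyl{4-methoxy-5-[(4S)-4-{[(4-methoxybenzyl)oxy]methyl}-2,2-dimethyl-1,3-dioxolan-4-yl]-2-methylphenoxy}dimethylsilane
Conditions: TBSCl (1.3 equiv), imidazole (2.5 equiv), DMF, rt
Reagents that add atoms: tert-butyldimethylsilyl chloride, CC(C)(C)[Si](C)(C)Cl
Why: Standard silylation of a phenol with TBSCl and imidazole, which shields the 4-methoxyphenol from oxidation to the quinone in the next step and from acylation later.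

Step 11
Reactants: 19 tert-butyl{4-methoxy-5-[(4S)-4-{[(4-methoxybenzyl)oxy]methyl}-2,2-dimethyl-1,3-dioxolan-4-yl]-2-methylphenoxy}dimethylsilane
Product: 20 [(4S)-4-{5-[(tert-butyldimethylsilyl)oxy]-2-methoxy-4-methylphenyl}-2,2-dimethyl-1,3-dioxolan-4-yl]methanol
Conditions: DDQ (1.3 equiv), CH2Cl2/pH 7 phosphate buffer (10:1), 0 °C
Reagents that add atoms: none
Why: Oxidative PMB cleavage with DDQ proceeds by hydride abstraction from the para-methoxybenzylic CH2, the most easily oxidised C–H site of 19 because the other arene has a fully substituted benzylic carbon on one side and a methyl group meta to its OMe on the other, and the buffered two-phase medium spares ketal and silyl ether.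

Step 12
Reactants: 20 [(4S)-4-{5-[(tert-butyldimethylsilyl)oxy]-2-methoxy-4-methylphenyl}-2,2-dimethyl-1,3-dioxolan-4-yl]methanol; 21 (E)-2-methylbut-2-enoyl chloride (tigloyl chloride)
Product: 22 [(4R)-4-{5-[(tert-butyldimethylsilyl)oxy]-2-methoxy-4-methylphenyl}-2,2-dimethyl-1,3-dioxolan-4-yl]methyl (E)-2-methylbut-2-enoate
Conditions: tigloyl chloride (1.5 equiv), pyridine (3 equiv), DMAP (10 mol %), CH2Cl2, 0 °C → rt
Reagents that add atoms: none
Why: DMAP-catalysed acylation of the neopentyl-type primary alcohol with the acid chloride; pyridine instead of a trialkylamine avoids vinylketene formation and deconjugation, and the E geometry of the tiglate is the stable one.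

Step 13
Reactants: 22 [(4R)-4-{5-[(tert-butyldimethylsilyl)oxy]-2-methoxy-4-methylphenyl}-2,2-dimethyl-1,3-dioxolan-4-yl]methyl (E)-2-methylbut-2-enoate
Product: 23 (2R)-2-{5-[(tert-butyldimethylsilyl)oxy]-2-methoxy-4-methylphenyl}-2,3-dihydroxypropyl (E)-2-methylbut-2-enoate
Conditions: AcOH/H2O (4:1), 40 °C
Reagents that add atoms: none
Why: Ketal hydrolysis in aqueous acetic acid breaks the C–O bonds at the ketal carbon and not the benzylic C–O bond, whose ionisation is disfavoured by two β-oxygen substituents, while the aryl silyl ether and the hindered conjugated ester tolerate the medium.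

Step 14
Reactants: 23 (2R)-2-{5-[(tert-butyldimethylsilyl)oxy]-2-methoxy-4-methylphenyl}-2,3-dihydroxypropyl (E)-2-methylbut-2-enoate
Product: 24 (2R)-3-acetoxy-2-{5-[(tert-butyldimethylsilyl)oxy]-2-methoxy-4-methylphenyl}-2-hydroxypropyl (E)-2-methylbut-2-enoate
Conditions: Ac2O (1.2 equiv), pyridine (3 equiv), CH2Cl2, 0 °C
Reagents that add atoms: acetic anhydride, CC(=O)OC(C)=O
Why: Chemoselective acetylation, since a primary alcohol reacts far faster than the tertiary benzylic hydroxyl, and carrying it out at once on the fresh diol leaves little time for a 1,3-shift of the tigloyl group, the only process that could erode the configuration.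

Step 15
Reactants: 24 (2R)-3-acetoxy-2-{5-[(tert-butyldimethylsilyl)oxy]-2-methoxy-4-methylphenyl}-2-hydroxypropyl (E)-2-methylbut-2-enoate
Product: 25 (2R)-3-acetoxy-2-hydroxy-2-(5-hydroxy-2-methoxy-4-methylphenyl)propyl (E)-2-methylbut-2-enoate (CNP0219919.1)
Conditions: TBAF (1.1 equiv), AcOH (1.2 equiv), THF, 0 °C
Reagents that add atoms: none
Why: Fluoride-mediated desilylation cleaves the aryl silyl ether rapidly at 0 °C, and buffering with acetic acid keeps phenoxide and alkoxide basicity too low for ester cleavage or acyl migration.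

**Compound list**
1 | 2-bromoprop-2-en-1-ol | OCC(Br)=C | starting material
2 | ethynyltrimethylsilane | C#C[Si](C)(C)C | starting material
3 | 2-methylidene-4-(trimethylsilyl)but-3-yn-1-ol | C=C(CO)C#C[Si](C)(C)C | intermediate
4 | {(2R)-2-[(trimethylsilyl)ethynyl]oxiran-2-yl}methanol | OC[C@]1(C#C[Si](C)(C)C)CO1 | intermediate
5 | [(2R)-2-ethynyloxiran-2-yl]methanol (not isolated) | OC[C@]1(C#C)CO1 | intermediate
6 | (2R)-2-ethynyl-3-[(4-methoxybenzyl)oxy]propane-1,2-diol | COc1ccc(COC[C@](O)(CO)C#C)cc1 | intermediate
7 | (4S)-4-ethynyl-4-{[(4-methoxybenzyl)oxy]methyl}-2,2-dimethyl-1,3-dioxolane | COc1ccc(COC[C@]2(COC(C)(C)O2)C#C)cc1 | intermediate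
8 | 1-[(4S)-4-{[(4-methoxybenzyl)oxy]methyl}-2,2-dimethyl-1,3-dioxolan-4-yl]ethan-1-one | COc1ccc(COC[C@]2(COC(C)(C)O2)C(C)=O)cc1 | intermediate
9 | potassium enolate of 8 (not isolated) | COc1ccc(COC[C@]2(COC(C)(C)O2)C(=C)[O-])cc1.[K+] | intermediate
10 | 1-[(4S)-4-{[(4-methoxybenzyl)oxy]methyl}-2,2-dimethyl-1,3-dioxolan-4-yl]ethenyl trifluoromethanesulfonate | COc1ccc(COC[C@]2(COC(C)(C)O2)C(=C)OS(=O)(=O)C(F)(F)F)cc1 | intermediate
11 | trimethyl{1-[(4S)-4-{[(4-methoxybenzyl)oxy]methyl}-2,2-dimethyl-1,3-dioxolan-4-yl]ethenyl}stannane | COc1ccc(COC[C@]2(COC(C)(C)O2)C(=C)[Sn](C)(C)C)cc1 | intermediate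
12 | hexacarbonylchromium | O=C=[Cr](=C=O)(=C=O)(=C=O)(=C=O)=C=O | starting material
13 | 1-[(4S)-4-{[(4-methoxybenzyl)oxy]methyl}-2,2-dimethyl-1,3-dioxolan-4-yl]ethenyllithium (not isolated) | COc1ccc(COC[C@]2(COC(C)(C)O2)C(=C)[Li])cc1 | intermediate
14 | lithium pentacarbonyl{2-[(4S)-4-{[(4-methoxybenzyl)oxy]methyl}-2,2-dimethyl-1,3-dioxolan-4-yl]prop-2-enoyl}chromate (not isolated) | COc1ccc(COC[C@]2(COC(C)(C)O2)C(=C)C([O-])=[Cr](=C=O)(=C=O)(=C=O)(=C=O)=C=O)cc1.[Li+] | intermediate
15 | pentacarbonyl{methoxy[1-((4S)-4-{[(4-methoxybenzyl)oxy]methyl}-2,2-dimethyl-1,3-dioxolan-4-yl)ethenyl]methylidene}chromium | COc1ccc(COC[C@]2(COC(C)(C)O2)C(=C)C(OC)=[Cr](=C=O)(=C=O)(=C=O)(=C=O)=C=O)cc1 | intermediate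
16 | propyne | CC#C | starting material
17 | tricarbonyl(η6-arene)chromium complex of 18 (not isolated) | COc1ccc(COC[C@]2(COC(C)(C)O2)c3cc(O)c(C)cc3OC)cc1.O=C=[Cr](=C=O)=C=O | intermediate
18 | 4-methoxy-5-[(4S)-4-{[(4-methoxybenzyl)oxy]methyl}-2,2-dimethyl-1,3-dioxolan-4-yl]-2-methylphenol | COc1ccc(COC[C@]2(COC(C)(C)O2)c3cc(O)c(C)cc3OC)cc1 | intermediate
19 | tert-butyldimethylsilyl ether of 18 | COc1ccc(COC[C@]2(COC(C)(C)O2)c3cc(O[Si](C)(C)C(C)(C)C)c(C)cc3OC)cc1 | intermediate
20 | [(4S)-4-{5-[(tert-butyldimethylsilyl)oxy]-2-methoxy-4-methylphenyl}-2,2-dimethyl-1,3-dioxolan-4-yl]methanol | OC[C@]1(COC(C)(C)O1)c2cc(O[Si](C)(C)C(C)(C)C)c(C)cc2OC | intermediate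
21 | (E)-2-methylbut-2-enoyl chloride | C/C=C(\C)C(=O)Cl | starting material
22 | [(4R)-4-{5-[(tert-butyldimethylsilyl)oxy]-2-methoxy-4-methylphenyl}-2,2-dimethyl-1,3-dioxolan-4-yl]methyl (E)-2-methylbut-2-enoate | C/C=C(\C)C(=O)OC[C@]1(COC(C)(C)O1)c2cc(O[Si](C)(C)C(C)(C)C)c(C)cc2OC | intermediate
23 | (2R)-2-{5-[(tert-butyldimethylsilyl)oxy]-2-methoxy-4-methylphenyl}-2,3-dihydroxypropyl (E)-2-methylbut-2-enoate | C/C=C(\C)C(=O)OC[C@](O)(CO)c1cc(O[Si](C)(C)C(C)(C)C)c(C)cc1OC | intermediate
24 | (2R)-3-acetoxy-2-{5-[(tert-butyldimethylsilyl)oxy]-2-methoxy-4-methylphenyl}-2-hydroxypropyl (E)-2-methylbut-2-enoate | C/C=C(\C)C(=O)OC[C@](O)(COC(C)=O)c1cc(O[Si](C)(C)C(C)(C)C)c(C)cc1OC | intermediate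
25 | (2R)-3-acetoxy-2-hydroxy-2-(5-hydroxy-2-methoxy-4-methylphenyl)propyl (E)-2-methylbut-2-enoate | C/C=C(\C)C(=O)OC[C@](O)(COC(C)=O)c1cc(O)c(C)cc1OC | target

Total step count: 15. Longest linear sequence: 15 steps (1 to 25); 2, 12, 16 and 21 enter as purchased materials.

**Steps most likely to fail**

Step 8 (formation of the carbene complex). What may go wrong: β-elimination of the dioxolane oxygen from the alkenyllithium before it is captured, or slow addition to Cr(CO)6 because the carbanion sits beside a quaternary carbon. The fallback runs from 10 and 12 back to 15 and reverses the polarity of the C–Cr bond formation, so that no alkenyllithium is needed. Hydroxycarbonylation of 10 [Pd(OAc)2, dppp, CO (1 atm), H2O, Et3N, DMF, 60 °C] should give the acrylic acid F1. 1-Chloro-N,N,2-trimethylprop-1-en-1-amine in CH2Cl2 converts it under neutral conditions into the acid chloride F2. Reduction of 12 with NaC10H8 (sodium naphthalenide) in THF at −78 °C gives disodium pentacarbonylchromate F3. Its acylation by F2 gives the sodium acylchromate F4, and MeOTf methylates this to 15.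

Step 9 (benzannulation). What may go wrong: decomposition of the crowded complex before alkyne uptake, insertion without CO incorporation, or escape of the gaseous alkyne. The fallback runs from 16 and 11 back to 18 and reaches the same dienylketene without chromium through a Moore rearrangement. Trichloroacetyl chloride and Zn(Cu) in Et2O generate dichloroketene F5, which adds to 16 in a [2+2] sense to give 4,4-dichloro-3-methylcyclobut-2-en-1-one F6. Hydrolysis in concentrated H2SO4 gives 3-methylcyclobut-3-ene-1,2-dione F7. Alkenyllithium 13, made from 11 as in step 8, is added to F7 in THF at −78 °C, where the bulky nucleophile should prefer the carbonyl group flanked by the ring CH. The lithium alkoxide F8 is methylated in the same flask with MeOTf to the 4-alkenyl-4-methoxycyclobutenone F9 (both epimers at the ring carbon serve). Heating in toluene at 110 °C opens the four-membered ring, with the methoxy group turning outward, to the metal-free dienylketene F10. Its six-electron closure and enolisation give 18.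

Step 13 (ketal hydrolysis with the tiglate in place). What may go wrong: an acid-promoted shift of the tigloyl group from one primary oxygen to the other, which would erode the enantiomeric purity because the two arms differ only in their acyl groups, or ionisation at the benzylic C–O bond. The fallback runs from 19 back to 24 and inverts the order of events, so that acid meets no ester and the last hydroxyl is freed oxidatively at neutral pH. Hydrolysis of 19 (AcOH/H2O, 40 °C) gives the PMB-protected diol F11. Ac2O/pyridine acetylates its primary hydroxyl to the acetate F12. DDQ in buffered CH2Cl2 removes the PMB group to give the hydroxy acetate F13, and immediate acylation with 21 (pyridine, DMAP, CH2Cl2, 0 °C) gives 24.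

**Further compounds**
F1 | step 8 | 2-[(4S)-4-{[(4-methoxybenzyl)oxy]methyl}-2,2-dimethyl-1,3-dioxolan-4-yl]prop-2-enoic acid | COc1ccc(COC[C@]2(COC(C)(C)O2)C(=C)C(=O)O)cc1
F2 | step 8 | 2-[(4S)-4-{[(4-methoxybenzyl)oxy]methyl}-2,2-dimethyl-1,3-dioxolan-4-yl]prop-2-enoyl chloride | COc1ccc(COC[C@]2(COC(C)(C)O2)C(=C)C(=O)Cl)cc1
F3 | step 8 | disodium pentacarbonylchromate Na2Cr(CO)5 | [Na+].[Na+].O=C=[Cr-2](=C=O)(=C=O)(=C=O)=C=O
F4 | step 8 | sodium pentacarbonyl{2-[(4S)-4-{[(4-methoxybenzyl)oxy]methyl}-2,2-dimethyl-1,3-dioxolan-4-yl]prop-2-enoyl}chromate | COc1ccc(COC[C@]2(COC(C)(C)O2)C(=C)C([O-])=[Cr](=C=O)(=C=O)(=C=O)(=C=O)=C=O)cc1.[Na+]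
F5 | step 9 | dichloroketene | ClC(Cl)=C=O
F6 | step 9 | 4,4-dichloro-3-methylcyclobut-2-en-1-one | CC1=CC(=O)C1(Cl)Cl
F7 | step 9 | 3-methylcyclobut-3-ene-1,2-dione | CC1=CC(=O)C1=O
F8 | step 9 | lithium 1-{1-[(4S)-4-{[(4-methoxybenzyl)oxy]methyl}-2,2-dimethyl-1,3-dioxolan-4-yl]ethenyl}-3-methyl-4-oxocyclobut-2-en-1-olate (both ring epimers) | COc1ccc(COC[C@]2(COC(C)(C)O2)C(=C)C3([O-])C=C(C)C3=O)cc1.[Li+]
F9 | step 9 | 4-methoxy-4-{1-[(4S)-4-{[(4-methoxybenzyl)oxy]methyl}-2,2-dimethyl-1,3-dioxolan-4-yl]ethenyl}-2-methylcyclobut-2-en-1-one (both ring epimers) | COc1ccc(COC[C@]2(COC(C)(C)O2)C(=C)C3(OC)C=C(C)C3=O)cc1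
F10 | step 9 | (3E)-4-methoxy-5-[(4S)-4-{[(4-methoxybenzyl)oxy]methyl}-2,2-dimethyl-1,3-dioxolan-4-yl]-2-methylhexa-1,3,5-trien-1-one | COc1ccc(COC[C@]2(COC(C)(C)O2)C(=C)/C(OC)=C\C(C)=C=O)cc1
F11 | step 13 | (2R)-2-{5-[(tert-butyldimethylsilyl)oxy]-2-methoxy-4-methylphenyl}-3-[(4-methoxybenzyl)oxy]propane-1,2-diol | COc1ccc(COC[C@](O)(CO)c2cc(O[Si](C)(C)C(C)(C)C)c(C)cc2OC)cc1
F12 | step 13 | 2-{5-[(tert-butyldimethylsilyl)oxy]-2-methoxy-4-methylphenyl}-2-hydroxy-3-[(4-methoxybenzyl)oxy]propyl acetate, configuration as in 24 | COc1ccc(COC[C@](O)(COC(C)=O)c2cc(O[Si](C)(C)C(C)(C)C)c(C)cc2OC)cc1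
F13 | step 13 | 2-{5-[(tert-butyldimethylsilyl)oxy]-2-methoxy-4-methylphenyl}-2,3-dihydroxypropyl acetate, configuration as in 24 | OC[C@](O)(COC(C)=O)c1cc(O[Si](C)(C)C(C)(C)C)c(C)cc1OC
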